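How much G can the flask hold within the time allowed, and when?

| flask | L | J | remark | time |
|---|---|---|---|---|
| Monday's | 0.021 M | 1.5 equiv | run made earlier |  |
| Wednesday's | 0.048 M | 1.5 equiv | run made earlier |  |
| flask | 0.032 M | 1.50 equiv |  | 2.0 h |

- Monday's (time / min: G / %, L / %): 12.0: 9, 73; 20.0: 10, 62; 30.0: 9, 50; 50.0: 14, 32; 80.0: 12, 18
- Wednesday's (time / min: G / %, L / %): 12.0: 14, 67; 20.0: 20, 53; 30.0: 23, 39; 50.0: 26, 24; 80.0: 23, 13

(scatter of a reading: 1.5 percentage points)

1. time, not beyond 2.0 h, at which the flask holds most G
2. the amount of G, in percent of the L charged, at that time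
3. earliest time at which at least nineteen twentieths of that best amount are there
4. latest time at which they still are

- the earlier runs were read with a standard deviation of 1.5 percentage points

First, how does the lost L divide? We compare G with the rest of the L lost, at 20.0 min in both runs. These odds are 0.357 on Monday and 0.741 on Wednesday, higher on Wednesday. From Monday to Wednesday the odds grow 2.08-fold and the charged cJ 2.29-fold, so we treat them as proportional, within the scatter. Their mean ratio, 10.8 M⁻¹, is our split constant b, the odds of G against the rest per unit of charged cJ, a selectivity factor. The flask charges cJ 0.0480 M, so its odds are 0.519 and G's share of the lost L is 34.2%.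

Second, how much of that share stands at the peak? Wednesday's highest reading, 26%, against its reckoned share of 43.8%, gives a fraction of 0.594. Carried to the flask, this gives 20.3%.

Third, when? Both runs read highest at 50.0 min, so we expect the flask's peak near that time.

The forecast gives 17.5% at 0.83 h, with the window from 0.59 h to 1.15 h, noting that “The yield of G also rises with concentration”. Our 20.3% stands above its best.

The flask gives 19.4% at 0.886 h, with the window from 0.599 h to 1.28 h, so the forecast stands within its margins.

    J + X → Q (k = 28.0 M⁻¹ s⁻¹)
    J + E → G (k = 2.20 M⁻¹ s⁻¹)
    G ⇌ Z (K = 8.00, k = 1.50 × 10⁻⁴ s⁻¹)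
    E ⇌ X (K = 2.90, k = 0.150 s⁻¹)
    L ⇌ E (K = 0.00220, k = 0.00370 s⁻¹)

In the scheme, E is the fork: J takes it to G, or it passes to X and on to Q. At 0.886 h the flask holds G 19.4% and Z, formed from G, 6.77%, against Q 47.5%, which makes the odds 0.551 against our 0.519. The neighbouring flask charges 0.054 M of L at the same equivalents, so its cJ is 0.0810 M, its reckoned odds 0.876 and its reckoned peak 27.7%. At 2.00 h the neighbouring flask shows odds of 0.808, and its best G over the time allowed is 27.4%.

(The readings come from a simulation for an exercise, noise included.)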